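**Remarks on the chemistry.** Positions are given in carotenoid numbering (C1–C20, primed for the furanoid half). Compounds 8–11 are carried as mixtures of epimers at C6, which becomes a carbonyl carbon in step 9. Z isomers formed at C11=C12 and C11'=C12' in the two Wittig steps are assumed to equilibrate thermally to the all-E compounds, as these hindered Z bonds normally do.

## The problem

The target 28 is a C40 carotenoid with a (3S,5R,6R)-3,5,6-trihydroxy-5,6-dihydro end group (ring A) and a (3'S,5'R,8'R)-5',8'-epoxy end group (a 2,5-dihydrofuran fused to the second cyclohexane). An all-E chain of eight conjugated double bonds joins them and has to be assembled by olefinations that are E-selective or can be equilibrated. The six stereocentres sit in two groups of three that cannot influence each other across the chain, so each end must be set on its own. Within ring A the quaternary carbinol C5 and the secondary carbinol C3 can direct C6, which lies between the fully substituted C1 and C5. In the furanoid end C5' and the geometry of the neighbouring double bond can direct C8'. Both ends carry the same 3S-hydroxyl and 5R-oxygen, so one building block can serve both. The polyene is sensitive to light, oxygen and acid; the tertiary allylic C6 hydroxyl ionises with acid; the doubly allylic C8'–O bond epimerises with acid and would be expelled by a carbanion at C11'. The feature that invites the key step is that C1–C6 with the three ring methyl groups and C7 are the ten carbons of linalool, with the linalool carbinol as C5. A hydrogen atom delivered to C2 of the C1=C2 alkene leaves a tertiary radical at C1, six atoms from a C6 ketone.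

## Retrosynthesis

**C11'=C12' and the silyl groups.** Target 28 is traced to its 3,3'-bis-silyl ether 27, and 27 is cut at C11'=C12' into the C25 phosphonium salt 26 and the furanoid C15 aldehyde 22. This polarity is chosen because an ylide at C11' would be conjugated to C9', next to the C8'–O bond, and could open the dihydrofuran. A central C15=C15' cut would need two C20 units, each several steps longer. The forward Wittig reaction must run without free base, and the silyl groups must come off with fluoride, not acid.

**C11=C12 and the linker.** Salt 26 is cut at C11=C12 into the ring A C15 aldehyde 19 and the C10 bis-phosphonium salt 25, which comes from diol 24 and the commercial dialdehyde 23. A linker that carries both ylide carbons lets both end groups enter as aldehydes. Using 23 directly would force the furanoid half to be the ylide. The forward reaction must stop after one olefination of 25.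

**Both end groups from one ester.** Aldehyde 22 comes from alcohol 21 and ester 20, and 20 is traced to the dihydroxy ester 17 by cutting the O5'–C8' bond with a shift of the double bond to C7=C8. Aldehyde 19 comes from the same ester 17 through alcohol 18. This cut avoids a second ring synthesis and keeps C5' untouched. Its demand is that closure on the allyl cation be faster than rotation about C7–C8, so it is placed at the ester stage, where only the C6 hydroxyl can ionise and the chain is short.

**C7=C8.** Ester 17 is cut at C7=C8 into the ring A aldehyde 15 and the C5 phosphonate 16. The neighbouring cut at C6–C7 would leave the C6 configuration to a nucleophilic addition of uncertain facial sense. A cut at C9=C10 would need olefination of a methyl ketone with poor E/Z control. The forward reaction must olefinate a neopentyl aldehyde that bears a free tertiary hydroxyl.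

**Adjusting C7.** Aldehyde 15 comes from triol 14, and 14 from the silyl-protected ring compound 13. One fluoride step must free O5 and C7 and leave the C3 silyl ether.

**C1–C6, the key cut.** Ring compound 13 is cut between C1 and C6 to the acyclic alkenyl ketone 12. Of all ring bonds only this one leaves a chain with the linalool skeleton and the C5 carbinol already in place. Cuts at C5–C6 or C4–C5 would have to create the quaternary carbinol. Polar cyclisations of 12 would bond C6 to C2, so the bond is made by a radical. The precursor has two stereocentres instead of three and no ring.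

**Oxidation levels of the chain.** Ketone 12 is traced through alcohol 11, allylic alcohol 10, silyl ether 9 and diol 8 to enone 7. The C6 ketone comes from a carbinol, the C3 carbinol from reagent-controlled reduction of the enone, and the C6 and C7 oxygens from dihydroxylation of the vinyl group. The dihydroxylation is done while C1=C2 is deactivated as the enone, and C3 is reduced before C6 is oxidised so that only one ketone is present.

**The C3 oxygen.** Enone 7 is traced through the tertiary allylic alcohol 6 and epoxide 3 to silyl ether 2 and (R)-linalool 1. The epoxide route moves oxygen to C3 without the regioisomer mixture of a singlet-oxygen ene reaction. Linalool supplies C5 in the right configuration.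

## Roads not taken

**Alternative 1:** The cut is the C5'–O bond of the oxolane ring, with C6'=C7' added later by dehydration. In the forward key step camphorsulfonic acid makes a C8' hydroxyl, set beforehand, open a 5',6'-epoxide syn to the C3' oxygen at C5' with inversion, giving the 6'-hydroxy-7',8'-dihydro furanoid unit A1.
- Merits: C8' is set on its own and does not depend on C5', and 5-exo epoxide opening is a classical oxolane synthesis.
- Weak points: inversion at a fully substituted carbon under acid may be eroded by cation character; the syn-epoxide and a separate asymmetric step for C8' are needed; dehydration follows; ring A still needs its own synthesis.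
- Comparison: this road is the more secure one for C8', which the chosen plan derives from a cation geometry. The chosen plan sets against this that C5' is never touched, that both end groups come from ester 17, and that the furanoid ring costs one step.

**Alternative 2:** The cut is C5–C6 of ring A. In the forward key step a chiral aminoindanol-derived triazolium carbene turns a C6 aldehyde into an acyl anion equivalent that adds to a C5 methyl ketone, closing the ring as the α-ketol A2.
- Merits: the step is catalytic, starts from a cheap achiral feedstock, avoids radical fragmentation and selenium or chromium reagents, and A2 could serve both end groups.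
- Weak points: the aldehyde is neopentyl, so the Breslow intermediate forms slowly; the ketone acceptor is enolisable; the C3 centre must be made beforehand and may be mismatched with the catalyst; A2 lacks C7, and the C6 centre is left to a later addition to a ketone flanked by two quaternary carbons.
- Comparison: this road reaches a ring A building block in fewer steps. The chosen plan sets against this that C5 comes from the chiral pool, that C7 is already attached, and that C6 is set in the ring closure.

**Alternative 3:** The cut is the O–C8' bond. In the forward key step Ph3PAuCl/AgBF4 (monovalent gold) activates the C7'=C8' bond of an allene spanning C6'–C8', and the tertiary C5' hydroxyl adds to C8', transferring the allene axis to the new centre and giving the furanoid bis-silyl ether A3, which is the silyl ether of alcohol 21.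
- Merits: chirality transfer in gold cyclisations of α-hydroxyallenes is well precedented, and the conditions are neutral.
- Weak points: the allene axis must itself be made selectively next to the fully substituted C6'; a vinylallene can racemise or undergo a Nazarov-type closure under gold; only one half of the target is addressed.
- Comparison: this road controls C8' by an explicit stereochemical element and avoids acid, and is better there. The chosen plan sets against this that it needs no separate stereocontrol element for the furanoid half, shares one intermediate between both halves, and keeps epimer separation with acid recycling in reserve.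

Key step: step 10

## Route

Step 1
Reactants: 1 (R)-linalool
Product: 2 triethyl{[(3R)-3,7-dimethylocta-1,6-dien-3-yl]oxy}silane
Conditions: Et3SiOTf, 2,6-lutidine, CH2Cl2, −78 → 0 °C
Reagents that add atoms: triethylsilyl triflate, CC[Si](CC)(CC)OS(=O)(=O)C(F)(F)F
Why: Silylation of a tertiary alcohol with a silyl triflate; the ether stops O5 from opening the later epoxide and protects the vinyl carbinol from chromate transposition in step 4.

Step 2
Reactants: 2 triethyl{[(3R)-3,7-dimethylocta-1,6-dien-3-yl]oxy}silane
Product: 3 {[(3R)-5-(3,3-dimethyloxiran-2-yl)-3-methylpent-1-en-3-yl]oxy}triethylsilane (both epoxide epimers)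
Conditions: mCPBA, NaHCO3, CH2Cl2, 0 °C
Reagents that add atoms: 3-chloroperbenzoic acid, O=C(OO)c1cccc(Cl)c1
Why: Prilezhaev epoxidation; the trisubstituted alkene is far more nucleophilic than the vinyl group, and the epoxide configuration is lost in step 3.

Step 3
Reactants: 3 {[(3R)-5-(3,3-dimethyloxiran-2-yl)-3-methylpent-1-en-3-yl]oxy}triethylsilane
Product: 6 (3E,6R)-2,6-dimethyl-6-[(triethylsilyl)oxy]octa-3,7-dien-2-ol, via hydroxy selenide 4 (not isolated), via selenoxide 5 (not isolated)
Conditions: (PhSe)2, NaBH4, EtOH, reflux; then H2O2 (30 %), THF, 0 °C → rt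
Reagents that add atoms: none
Why: Sharpless–Lauer conversion of an epoxide into an allylic alcohol: phenylselenide opens the epoxide at its secondary carbon and the selenoxide eliminates syn, away from the carbinol carbon, so only the E tertiary allylic alcohol should form.

Step 4
Reactants: 6 (3E,6R)-2,6-dimethyl-6-[(triethylsilyl)oxy]octa-3,7-dien-2-ol
Product: 7 (6R)-2,6-dimethyl-6-[(triethylsilyl)oxy]octa-2,7-dien-4-one
Conditions: pyridinium chlorochromate (C5H5NH[CrO3Cl]), 4 Å MS, CH2Cl2, rt
Reagents that add atoms: none
Why: Babler–Dauben oxidative 1,3-transposition: the chromate ester of the tertiary allylic alcohol rearranges and is oxidised, which puts the carbonyl at C3 and restores the C1=C2 alkene.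

Step 5
Reactants: 7 (6R)-2,6-dimethyl-6-[(triethylsilyl)oxy]octa-2,7-dien-4-one
Product: 8 (6R)-7,8-dihydroxy-2,6-dimethyl-6-[(triethylsilyl)oxy]oct-2-en-4-one (epimers at the secondary carbinol, carotenoid C6)
Conditions: OsO4 (2 mol %), N-methylmorpholine N-oxide, acetone/H2O, 0 °C → rt
Reagents that add atoms: N-methylmorpholine N-oxide, C[N+]1([O-])CCOCC1; water, O
Why: Upjohn dihydroxylation; osmylation should prefer the isolated vinyl group to the electron-poor β,β-disubstituted enone, and the unselective new centre is removed in step 9.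

Step 6
Reactants: 8 (6R)-7,8-dihydroxy-2,6-dimethyl-6-[(triethylsilyl)oxy]oct-2-en-4-one
Product: 9 (6R)-7-hydroxy-2,6-dimethyl-6,8-bis[(triethylsilyl)oxy]oct-2-en-4-one (C7 epimers)
Conditions: Et3SiCl (1.05 equiv), imidazole, CH2Cl2, −40 → 0 °C
Reagents that add atoms: chlorotriethylsilane, CC[Si](CC)(CC)Cl
Why: Silylation selective for the primary hydroxyl; the secondary hydroxyl next to the silyloxy-bearing quaternary carbon reacts much more slowly.

Step 7
Reactants: 9 (6R)-7-hydroxy-2,6-dimethyl-6,8-bis[(triethylsilyl)oxy]oct-2-en-4-one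
Product: 10 (3R,5R)-3,7-dimethyl-1,3-bis[(triethylsilyl)oxy]oct-6-ene-2,5-diol (C2 epimers)
Conditions: (S)-2-methyl-CBS-oxazaborolidine (0.5 equiv), catecholborane, toluene, −78 °C
Reagents that add atoms: none
Why: Corey–Bakshi–Shibata reduction of an enone with the alkenyl group as the large substituent; the (S)-catalyst should give the (R)-allylic alcohol under reagent control, which is the geometry that becomes 3S in the ring.

Step 8
Reactants: 10 (3R,5R)-3,7-dimethyl-1,3-bis[(triethylsilyl)oxy]oct-6-ene-2,5-diol
Product: 11 (3R,5R)-5-[(tert-butyldimethylsilyl)oxy]-3,7-dimethyl-1,3-bis[(triethylsilyl)oxy]oct-6-en-2-ol (C2 epimers)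
Conditions: t-BuMe2SiCl (1.2 equiv), imidazole, DMF, 0 °C → rt
Reagents that add atoms: tert-butylchlorodimethylsilane, CC(C)(C)[Si](C)(C)Cl
Why: Silylation of the unhindered allylic hydroxyl; the other secondary hydroxyl is flanked by the quaternary C5 and should stay free under these conditions.

Step 9
Reactants: 11 (3R,5R)-5-[(tert-butyldimethylsilyl)oxy]-3,7-dimethyl-1,3-bis[(triethylsilyl)oxy]oct-6-en-2-ol
Product: 12 (3R,5R)-5-[(tert-butyldimethylsilyl)oxy]-3,7-dimethyl-1,3-bis[(triethylsilyl)oxy]oct-6-en-2-one
Conditions: Dess–Martin periodinane, NaHCO3, CH2Cl2, 0 °C → rt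
Reagents that add atoms: none
Why: Dess–Martin oxidation of a hindered secondary alcohol to the ketone; both C6 epimers converge, and the buffer spares the silyl ethers.

Step 10
Reactants: 12 (3R,5R)-5-[(tert-butyldimethylsilyl)oxy]-3,7-dimethyl-1,3-bis[(triethylsilyl)oxy]oct-6-en-2-one
Product: 13 (1S,2R,4S)-4-[(tert-butyldimethylsilyl)oxy]-2,6,6-trimethyl-2-[(triethylsilyl)oxy]-1-{[(triethylsilyl)oxy]methyl}cyclohexan-1-ol
Conditions: Fe(acac)3 (50 mol %), PhSiH3 (2.5 equiv), EtOH (0.02 M), 60 °C
Reagents that add atoms: none
Why: An iron hydride formed from Fe(acac)3 (trivalent iron), PhSiH3 and ethanol transfers a hydrogen atom to C2 of the trisubstituted alkene, the tertiary C1 radical adds to the C6 carbonyl carbon, and the alkoxy radical is reduced by divalent iron or by hydrogen transfer from the medium to the alkoxide, which returns trivalent iron. The closest known reaction type is the iron-hydride hydrogen-atom-transfer reductive cyclisation of alkene-tethered ketones to tertiary cycloalkanols. Ring A closes in the 6-exo-trig mode on the C=O group, forming the C1–C6 bond with the oxygen outside the ring. The new centre C6 is controlled by C3 and C5 through a chair transition state: the chair that keeps the C3 silyloxy group and the C5 methyl group equatorial has the C5–O bond axial, since the other chair would put both groups syn-axial to a C1 methyl group. Within this chair the carbonyl should turn its oxygen axial, anti to the C5–O dipole, and the larger CH2OSiEt3 group equatorial, so that the C6 hydroxyl ends trans-diaxial to O5 (6R in the target). The step needs the alkoxy radical to be reduced faster than it fragments toward C5 or C7; the high iron loading and the hydrogen-donor solvent are meant to secure this, and the non-chelating silyl groups on O5 and O7 keep the carbonyl in the dipole-opposed conformation. Regioselectivity of hydrogen transfer is intrinsic, because there is one alkene and it gives a tertiary radical. Any C6 epimer would be a separable diastereomer that still serves the furanoid branch, where C6 becomes trigonal.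

Step 11
Reactants: 13 (1S,2R,4S)-4-[(tert-butyldimethylsilyl)oxy]-2,6,6-trimethyl-2-[(triethylsilyl)oxy]-1-{[(triethylsilyl)oxy]methyl}cyclohexan-1-ol
Product: 14 (1S,2R,4S)-4-[(tert-butyldimethylsilyl)oxy]-1-(hydroxymethyl)-2,6,6-trimethylcyclohexane-1,2-diol
Conditions: HF·pyridine, pyridine, THF, 0 °C → rt
Reagents that add atoms: none
Why: Fluoride cleavage of both triethylsilyl ethers, which are much more labile than the secondary tert-butyldimethylsilyl ether; O5 and C7 are freed in one operation.

Step 12
Reactants: 14 (1S,2R,4S)-4-[(tert-butyldimethylsilyl)oxy]-1-(hydroxymethyl)-2,6,6-trimethylcyclohexane-1,2-diol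
Product: 15 (1R,2R,4S)-4-[(tert-butyldimethylsilyl)oxy]-1,2-dihydroxy-2,6,6-trimethylcyclohexane-1-carbaldehyde
Conditions: IBX, DMSO, rt
Reagents that add atoms: none
Why: IBX oxidation of the only oxidisable (primary) alcohol; the tertiary alcohols are inert, IBX does not cleave 1,2-diols, and the aldehyde has no α-hydrogen.

Step 13
Reactants: 15 (1R,2R,4S)-4-[(tert-butyldimethylsilyl)oxy]-1,2-dihydroxy-2,6,6-trimethylcyclohexane-1-carbaldehyde; 16 ethyl (2E)-4-(diethoxyphosphoryl)-3-methylbut-2-enoate
Product: 17 ethyl (2E,4E)-5-[(1R,2R,4S)-4-[(tert-butyldimethylsilyl)oxy]-1,2-dihydroxy-2,6,6-trimethylcyclohexyl]-3-methylpenta-2,4-dienoate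
Conditions: LiN(SiMe3)2 (1.0 equiv per 16), THF/DMPU, −78 → 0 °C
Reagents that add atoms: none
Why: Horner–Wadsworth–Emmons olefination with the vinylogous C5 phosphonate forms the 7E bond and brings the 9E bond; the stabilised anion is too weak a base to deprotonate the tertiary alcohols, so an α-ketol shift of the hydroxy aldehyde is not expected.

Step 14
Reactants: 17 ethyl (2E,4E)-5-[(1R,2R,4S)-4-[(tert-butyldimethylsilyl)oxy]-1,2-dihydroxy-2,6,6-trimethylcyclohexyl]-3-methylpenta-2,4-dienoate
Product: 18 (1R,2R,4S)-4-[(tert-butyldimethylsilyl)oxy]-1-[(1E,3E)-5-hydroxy-3-methylpenta-1,3-dien-1-yl]-2,6,6-trimethylcyclohexane-1,2-diol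
Conditions: i-Bu2AlH (excess), CH2Cl2, −78 °C; aq. KNaC4H4O6
Reagents that add atoms: none
Why: 1,2-Reduction of a dienoate to the allylic alcohol with an aluminium hydride; the excess allows for the two free hydroxyls.

Step 15
Reactants: 18 (1R,2R,4S)-4-[(tert-butyldimethylsilyl)oxy]-1-[(1E,3E)-5-hydroxy-3-methylpenta-1,3-dien-1-yl]-2,6,6-trimethylcyclohexane-1,2-diol
Product: 19 (2E,4E)-5-[(1R,2R,4S)-4-[(tert-butyldimethylsilyl)oxy]-1,2-dihydroxy-2,6,6-trimethylcyclohexyl]-3-methylpenta-2,4-dienal
Conditions: MnO2, CH2Cl2, rt
Reagents that add atoms: none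
Why: Manganese dioxide oxidises the primary allylic alcohol; the tertiary alcohols cannot be oxidised.

Step 16
Reactants: 17 ethyl (2E,4E)-5-[(1R,2R,4S)-4-[(tert-butyldimethylsilyl)oxy]-1,2-dihydroxy-2,6,6-trimethylcyclohexyl]-3-methylpenta-2,4-dienoate
Product: 20 ethyl (2E)-3-[(2R,6S,7aR)-6-[(tert-butyldimethylsilyl)oxy]-4,4,7a-trimethyl-2,4,5,6,7,7a-hexahydro-1-benzofuran-2-yl]but-2-enoate
Conditions: camphorsulfonic acid (10 mol %), CH2Cl2, 4 Å MS, 0 °C → rt
Reagents that add atoms: none
Why: Acid-catalysed SN1' cyclodehydration through the allyl cation also involved in the epoxide-to-furanoid rearrangement of carotenoid 5,6-epoxides: the tertiary allylic C6 hydroxyl ionises, O5 captures C8, and C6=C7 forms because C6 has no β-hydrogen to lose. C5 is untouched, and O5 can reach C8 only on its own face of the 7E allyl cation, which places the side chain trans to the C5 methyl group (8'R). The ester keeps C7=C8 from rotating and leaves C6–OH as the only ionisable site.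

Step 17
Reactants: 20 ethyl (2E)-3-[(2R,6S,7aR)-6-[(tert-butyldimethylsilyl)oxy]-4,4,7a-trimethyl-2,4,5,6,7,7a-hexahydro-1-benzofuran-2-yl]but-2-enoate
Product: 21 (2E)-3-[(2R,6S,7aR)-6-[(tert-butyldimethylsilyl)oxy]-4,4,7a-trimethyl-2,4,5,6,7,7a-hexahydro-1-benzofuran-2-yl]but-2-en-1-ol
Conditions: i-Bu2AlH, CH2Cl2, −78 °C; aq. KNaC4H4O6
Reagents that add atoms: none
Why: 1,2-Reduction of the enoate to the allylic alcohol; the conditions are non-acidic, so C8' is not at risk.

Step 18
Reactants: 21 (2E)-3-[(2R,6S,7aR)-6-[(tert-butyldimethylsilyl)oxy]-4,4,7a-trimethyl-2,4,5,6,7,7a-hexahydro-1-benzofuran-2-yl]but-2-en-1-ol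
Product: 22 (2E)-3-[(2R,6S,7aR)-6-[(tert-butyldimethylsilyl)oxy]-4,4,7a-trimethyl-2,4,5,6,7,7a-hexahydro-1-benzofuran-2-yl]but-2-enal
Conditions: MnO2, CH2Cl2, rt
Reagents that add atoms: none
Why: Neutral manganese dioxide oxidation of the allylic alcohol to the enal.

Step 19
Reactants: 23 (2E,4E,6E)-2,7-dimethylocta-2,4,6-trienedial
Product: 24 (2E,4E,6E)-2,7-dimethylocta-2,4,6-triene-1,8-diol
Conditions: NaBH4, MeOH/THF, 0 °C
Reagents that add atoms: none
Why: Borohydride 1,2-reduction of both conjugated aldehyde groups.

Step 20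
Reactants: 24 (2E,4E,6E)-2,7-dimethylocta-2,4,6-triene-1,8-diol
Product: 25 [(2E,4E,6E)-2,7-dimethylocta-2,4,6-triene-1,8-diyl]bis(triphenylphosphonium) dibromide
Conditions: PPh3·HBr (2.1 equiv), MeOH, rt
Reagents that add atoms: triphenylphosphine hydrobromide, [Br-].c1ccc(cc1)[PH+](c1ccccc1)c1ccccc1
Why: Allylic alcohols and triphenylphosphine hydrobromide give allylic phosphonium salts through the allyl cation; the acid is harmless at this stage and the all-E salt is the stable isomer.

Step 21
Reactants: 19 (2E,4E)-5-[(1R,2R,4S)-4-[(tert-butyldimethylsilyl)oxy]-1,2-dihydroxy-2,6,6-trimethylcyclohexyl]-3-methylpenta-2,4-dienal; 25 [(2E,4E,6E)-2,7-dimethylocta-2,4,6-triene-1,8-diyl]bis(triphenylphosphonium) dibromide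
Product: 26 [(2E,4E,6E,8E,10E,12E)-13-[(1R,2R,4S)-4-[(tert-butyldimethylsilyl)oxy]-1,2-dihydroxy-2,6,6-trimethylcyclohexyl]-2,7,11-trimethyltrideca-2,4,6,8,10,12-hexaen-1-yl]triphenylphosphonium bromide
Conditions: 25 (3 equiv), NaOMe (1.0 equiv), CH2Cl2/MeOH, 0 °C → rt
Reagents that add atoms: none
Why: Wittig reaction; excess bis-salt and one equivalent of base should limit the linker to one olefination, and the ylide is conjugated only toward the diol end, where no leaving group sits.

Step 22
Reactants: 26 the C25 phosphonium bromide of step 21; 22 (2E)-3-[(2R,6S,7aR)-6-[(tert-butyldimethylsilyl)oxy]-4,4,7a-trimethyl-2,4,5,6,7,7a-hexahydro-1-benzofuran-2-yl]but-2-enal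
Product: 27 (3S,5R,6R,3'S,5'R,8'R)-3,3'-bis[(tert-butyldimethylsilyl)oxy]-5',8'-epoxy-5,6,5',8'-tetrahydro-β,β-carotene-5,6-diol
Conditions: NaN(SiMe3)2 (1.0 equiv), THF, −78 °C → rt; then EtOAc, 60 °C, dark, argon
Reagents that add atoms: none
Why: Wittig reaction with the preformed ylide, so that no free base can remove the γ-hydrogen at C8' of the enal; the furanoid half is the electrophile, so no carbanion develops next to the C8'–O bond. Warming should convert Z isomers into the all-E chain.

Step 23
Reactants: 27 (3S,5R,6R,3'S,5'R,8'R)-3,3'-bis[(tert-butyldimethylsilyl)oxy]-5',8'-epoxy-5,6,5',8'-tetrahydro-β,β-carotene-5,6-diol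
Product: 28 (3S,5R,6R,3'S,5'R,8'R)-5',8'-epoxy-5,6,5',8'-tetrahydro-β,β-carotene-3,5,6,3'-tetrol
Conditions: Bu4NF, AcOH, THF, rt, dark
Reagents that add atoms: none
Why: Fluoride desilylation of the two secondary silyl ethers under buffered conditions; neither the tertiary allylic diol nor the furanoid C8' sees acid.

## Compound list

1 | (R)-linalool, (3R)-3,7-dimethylocta-1,6-dien-3-ol | C=C[C@](C)(O)CCC=C(C)C | starting material
2 | triethyl{[(3R)-3,7-dimethylocta-1,6-dien-3-yl]oxy}silane | C=C[C@](C)(O[Si](CC)(CC)CC)CCC=C(C)C | intermediate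
3 | {[(3R)-5-(3,3-dimethyloxiran-2-yl)-3-methylpent-1-en-3-yl]oxy}triethylsilane (both epoxide epimers) | C=C[C@](C)(O[Si](CC)(CC)CC)CCC1OC1(C)C | intermediate
4 | (6R)-2,6-dimethyl-3-(phenylselanyl)-6-[(triethylsilyl)oxy]oct-7-en-2-ol (C3 epimers) | C=C[C@](C)(O[Si](CC)(CC)CC)CCC([Se]c1ccccc1)C(C)(C)O | intermediate (not isolated)
5 | (6R)-2,6-dimethyl-3-(phenylseleninyl)-6-[(triethylsilyl)oxy]oct-7-en-2-ol | C=C[C@](C)(O[Si](CC)(CC)CC)CCC([Se](=O)c1ccccc1)C(C)(C)O | intermediate (not isolated)
6 | (3E,6R)-2,6-dimethyl-6-[(triethylsilyl)oxy]octa-3,7-dien-2-ol | C=C[C@](C)(O[Si](CC)(CC)CC)C/C=C/C(C)(C)O | intermediate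
7 | (6R)-2,6-dimethyl-6-[(triethylsilyl)oxy]octa-2,7-dien-4-one | C=C[C@](C)(O[Si](CC)(CC)CC)CC(=O)C=C(C)C | intermediate
8 | (6R)-7,8-dihydroxy-2,6-dimethyl-6-[(triethylsilyl)oxy]oct-2-en-4-one (C7 epimers) | CC(C)=CC(=O)C[C@@](C)(O[Si](CC)(CC)CC)C(O)CO | intermediate
9 | (6R)-7-hydroxy-2,6-dimethyl-6,8-bis[(triethylsilyl)oxy]oct-2-en-4-one (C7 epimers) | CC(C)=CC(=O)C[C@@](C)(O[Si](CC)(CC)CC)C(O)CO[Si](CC)(CC)CC | intermediate
10 | (3R,5R)-3,7-dimethyl-1,3-bis[(triethylsilyl)oxy]oct-6-ene-2,5-diol (C2 epimers) | CC(C)=C[C@H](O)C[C@@](C)(O[Si](CC)(CC)CC)C(O)CO[Si](CC)(CC)CC | intermediate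
11 | (3R,5R)-5-[(tert-butyldimethylsilyl)oxy]-3,7-dimethyl-1,3-bis[(triethylsilyl)oxy]oct-6-en-2-ol (C2 epimers) | CC(C)=C[C@H](O[Si](C)(C)C(C)(C)C)C[C@@](C)(O[Si](CC)(CC)CC)C(O)CO[Si](CC)(CC)CC | intermediate
12 | (3R,5R)-5-[(tert-butyldimethylsilyl)oxy]-3,7-dimethyl-1,3-bis[(triethylsilyl)oxy]oct-6-en-2-one | CC(C)=C[C@H](O[Si](C)(C)C(C)(C)C)C[C@@](C)(O[Si](CC)(CC)CC)C(=O)CO[Si](CC)(CC)CC | intermediate
13 | (1S,2R,4S)-4-[(tert-butyldimethylsilyl)oxy]-2,6,6-trimethyl-2-[(triethylsilyl)oxy]-1-{[(triethylsilyl)oxy]methyl}cyclohexan-1-ol | CC[Si](CC)(CC)OC[C@@]1(O)C(C)(C)C[C@H](O[Si](C)(C)C(C)(C)C)C[C@@]1(C)O[Si](CC)(CC)CC | intermediate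
14 | (1S,2R,4S)-4-[(tert-butyldimethylsilyl)oxy]-1-(hydroxymethyl)-2,6,6-trimethylcyclohexane-1,2-diol | OC[C@@]1(O)C(C)(C)C[C@H](O[Si](C)(C)C(C)(C)C)C[C@@]1(C)O | intermediate
15 | (1R,2R,4S)-4-[(tert-butyldimethylsilyl)oxy]-1,2-dihydroxy-2,6,6-trimethylcyclohexane-1-carbaldehyde | O=C[C@@]1(O)C(C)(C)C[C@H](O[Si](C)(C)C(C)(C)C)C[C@@]1(C)O | intermediate
16 | ethyl (2E)-4-(diethoxyphosphoryl)-3-methylbut-2-enoate (triethyl 3-methyl-4-phosphonocrotonate) | CCOC(=O)/C=C(\C)CP(=O)(OCC)OCC | starting material
17 | ethyl (2E,4E)-5-[(1R,2R,4S)-4-[(tert-butyldimethylsilyl)oxy]-1,2-dihydroxy-2,6,6-trimethylcyclohexyl]-3-methylpenta-2,4-dienoate | CCOC(=O)/C=C(\C)/C=C/[C@@]1(O)C(C)(C)C[C@H](O[Si](C)(C)C(C)(C)C)C[C@@]1(C)O | intermediate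
18 | (1R,2R,4S)-4-[(tert-butyldimethylsilyl)oxy]-1-[(1E,3E)-5-hydroxy-3-methylpenta-1,3-dien-1-yl]-2,6,6-trimethylcyclohexane-1,2-diol | OC/C=C(\C)/C=C/[C@@]1(O)C(C)(C)C[C@H](O[Si](C)(C)C(C)(C)C)C[C@@]1(C)O | intermediate
19 | (2E,4E)-5-[(1R,2R,4S)-4-[(tert-butyldimethylsilyl)oxy]-1,2-dihydroxy-2,6,6-trimethylcyclohexyl]-3-methylpenta-2,4-dienal | O=C/C=C(\C)/C=C/[C@@]1(O)C(C)(C)C[C@H](O[Si](C)(C)C(C)(C)C)C[C@@]1(C)O | intermediate
20 | ethyl (2E)-3-[(2R,6S,7aR)-6-[(tert-butyldimethylsilyl)oxy]-4,4,7a-trimethyl-2,4,5,6,7,7a-hexahydro-1-benzofuran-2-yl]but-2-enoate | CCOC(=O)/C=C(\C)[C@H]1C=C2C(C)(C)C[C@H](O[Si](C)(C)C(C)(C)C)C[C@@]2(C)O1 | intermediate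
21 | (2E)-3-[(2R,6S,7aR)-6-[(tert-butyldimethylsilyl)oxy]-4,4,7a-trimethyl-2,4,5,6,7,7a-hexahydro-1-benzofuran-2-yl]but-2-en-1-ol | OC/C=C(\C)[C@H]1C=C2C(C)(C)C[C@H](O[Si](C)(C)C(C)(C)C)C[C@@]2(C)O1 | intermediate
22 | (2E)-3-[(2R,6S,7aR)-6-[(tert-butyldimethylsilyl)oxy]-4,4,7a-trimethyl-2,4,5,6,7,7a-hexahydro-1-benzofuran-2-yl]but-2-enal | O=C/C=C(\C)[C@H]1C=C2C(C)(C)C[C@H](O[Si](C)(C)C(C)(C)C)C[C@@]2(C)O1 | intermediate
23 | (2E,4E,6E)-2,7-dimethylocta-2,4,6-trienedial | O=C/C(C)=C/C=C/C=C(\C)C=O | starting material
24 | (2E,4E,6E)-2,7-dimethylocta-2,4,6-triene-1,8-diol | OC/C(C)=C/C=C/C=C(\C)CO | intermediate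
25 | [(2E,4E,6E)-2,7-dimethylocta-2,4,6-triene-1,8-diyl]bis(triphenylphosphonium) dibromide | [Br-].[Br-].c1ccccc1[P+](c1ccccc1)(c1ccccc1)C/C(C)=C/C=C/C=C(\C)C[P+](c1ccccc1)(c1ccccc1)c1ccccc1 | intermediate
26 | [(2E,4E,6E,8E,10E,12E)-13-[(1R,2R,4S)-4-[(tert-butyldimethylsilyl)oxy]-1,2-dihydroxy-2,6,6-trimethylcyclohexyl]-2,7,11-trimethyltrideca-2,4,6,8,10,12-hexaen-1-yl]triphenylphosphonium bromide | CC(/C=C/C=C(C)/C=C/[C@@]1(O)C(C)(C)C[C@H](O[Si](C)(C)C(C)(C)C)C[C@@]1(C)O)=C\C=C\C=C(C)\C[P+](c1ccccc1)(c1ccccc1)c1ccccc1.[Br-] | intermediate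
27 | (3S,5R,6R,3'S,5'R,8'R)-3,3'-bis[(tert-butyldimethylsilyl)oxy]-5',8'-epoxy-5,6,5',8'-tetrahydro-β,β-carotene-5,6-diol | CC(/C=C/C=C(C)/C=C/[C@@]1(O)C(C)(C)C[C@H](O[Si](C)(C)C(C)(C)C)C[C@@]1(C)O)=C\C=C\C=C(C)\C=C\C=C(/C)[C@H]1C=C2C(C)(C)C[C@H](O[Si](C)(C)C(C)(C)C)C[C@@]2(C)O1 | intermediate
28 | (3S,5R,6R,3'S,5'R,8'R)-5',8'-epoxy-5,6,5',8'-tetrahydro-β,β-carotene-3,5,6,3'-tetrol | CC(/C=C/C=C(C)/C=C/[C@@]1(O)C(C)(C)C[C@H](O)C[C@@]1(C)O)=C\C=C\C=C(C)\C=C\C=C(/C)[C@H]1C=C2C(C)(C)C[C@H](O)C[C@@]2(C)O1 | target

## Step count and least certain steps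

Total: 23 steps. Longest linear sequence: 18 steps (steps 1–13, then 16–18, 22 and 23; the branch through steps 14, 15 and 21–23 is equally long).

**Step 10 (key step).** The alkoxy radical formed on ring closure may fragment toward C5 or C7 before it is reduced, which would open the ring again or scramble C5 on re-closure. The tertiary radical may also take up hydrogen before it adds to the hindered carbonyl, and facial control at C6 may be incomplete because the steric and dipolar preferences in the chair are close. The fallback sets out from 12 and changes the way the radical and the alkoxide are made. Epoxidation of the C1=C2 alkene with mCPBA would give the epoxy ketone F1. Cp2TiCl (trivalent titanium, from Cp2TiCl2 and Zn) would open the epoxide to the same tertiary C1 radical, and the alkoxy radical formed on closure would be trapped at once by a second titanium centre, giving the C2-hydroxylated ring compound F2. The extra hydroxyl would be removed by Barton–McCombie deoxygenation through the imidazolyl thiocarbonate F3 (1,1'-thiocarbonyldiimidazole, then Bu3SnH and AIBN). The route is rejoined at 13.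

**Step 16.** Rotation about C7–C8 in the allyl cation before closure would erode the configuration at C8', and a pinacol-type 1,2-shift from C5 to the C6 cation may compete. The fallback sets out from 17 and gives up kinetic stereospecificity. The closure is run to the equilibrium mixture of 20 and its C8' epimer F4 (furanoid C8 epimers interconvert under the same acid), the diastereomers are separated by chromatography, and F4 is returned to the acid. The route is rejoined at 20.

**Step 7.** Reagent control may be eroded because the "small" side of the ketone is a neopentyl-type chain and the free C6 hydroxyl can bind borane. The fallback sets out from 9 and changes from asymmetric reduction to kinetic resolution. Luche reduction (NaBH4, CeCl3·7H2O) would give 10 together with its C3 epimer F5. Sharpless kinetic resolution (Ti(Oi-Pr)4, diisopropyl L-tartrate, t-BuOOH) should epoxidise the fast-reacting (S)-carbinol F5 to the epoxy alcohol F6 and leave 10, although the cis methyl group on the alkene will lower the rate ratio. The route is rejoined at 10.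

**Step 13.** Addition of the phosphonate anion to an aldehyde flanked by two quaternary carbons may be slow; base may then trigger an α-ketol shift of the hydroxy aldehyde, and the C9 geometry may be mixed. The fallback sets out from 15 and builds the chain as C3 plus C2. The neutral stabilised ylide Ph3P=CHC(O)CH3 in hot toluene would give the enone F7, and Horner–Wadsworth–Emmons reaction of F7 with triethyl phosphonoacetate and NaH would give 17 after removal of the 9Z isomer. The route is rejoined at 17.

**Step 21.** Statistical double olefination of the bis-salt and difficult separation of the two salts may lower the efficiency. The fallback sets out from 24 and desymmetrises the linker before coupling. One equivalent of PPh3·HBr would give the hydroxy phosphonium salt F8, which is separated from diol and bis-salt at this cheap stage. Wittig reaction of F8 with 19 (NaOMe) would give the C25 allylic alcohol F9, and CBr4/PPh3 followed by PPh3 would convert F9 through the bromide F10 into 26. The route is rejoined at 26.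

## Further compounds

F1 | step 10 | (3R,5R)-5-[(tert-butyldimethylsilyl)oxy]-5-(3,3-dimethyloxiran-2-yl)-3-methyl-1,3-bis[(triethylsilyl)oxy]pentan-2-one (epoxide epimers) | CC1(C)OC1[C@H](O[Si](C)(C)C(C)(C)C)C[C@@](C)(O[Si](CC)(CC)CC)C(=O)CO[Si](CC)(CC)CC
F2 | step 10 | compound 13 with an additional hydroxyl at carotenoid C2 (C2 epimers) | CC[Si](CC)(CC)OC[C@@]1(O)C(C)(C)C(O)[C@H](O[Si](C)(C)C(C)(C)C)C[C@@]1(C)O[Si](CC)(CC)CC
F3 | step 10 | O-(imidazol-1-ylthiocarbonyl) derivative of F2 at the C2 hydroxyl | CC[Si](CC)(CC)OC[C@@]1(O)C(C)(C)C(OC(=S)n2ccnc2)[C@H](O[Si](C)(C)C(C)(C)C)C[C@@]1(C)O[Si](CC)(CC)CC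
F4 | step 16 | ethyl (2E)-3-[(2S,6S,7aR)-6-[(tert-butyldimethylsilyl)oxy]-4,4,7a-trimethyl-2,4,5,6,7,7a-hexahydro-1-benzofuran-2-yl]but-2-enoate (C8' epimer of 20) | CCOC(=O)/C=C(\C)[C@@H]1C=C2C(C)(C)C[C@H](O[Si](C)(C)C(C)(C)C)C[C@@]2(C)O1
F5 | step 7 | (3R,5S)-3,7-dimethyl-1,3-bis[(triethylsilyl)oxy]oct-6-ene-2,5-diol (C2 epimers; carotenoid C3 epimer of 10) | CC(C)=C[C@@H](O)C[C@@](C)(O[Si](CC)(CC)CC)C(O)CO[Si](CC)(CC)CC
F6 | step 7 | (3R,5S)-5-[(2R)-3,3-dimethyloxiran-2-yl]-3-methyl-1,3-bis[(triethylsilyl)oxy]pentane-2,5-diol (C2 epimers) | CC1(C)O[C@@H]1[C@@H](O)C[C@@](C)(O[Si](CC)(CC)CC)C(O)CO[Si](CC)(CC)CC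
F7 | step 13 | (3E)-4-[(1R,2R,4S)-4-[(tert-butyldimethylsilyl)oxy]-1,2-dihydroxy-2,6,6-trimethylcyclohexyl]but-3-en-2-one | CC(=O)/C=C/[C@@]1(O)C(C)(C)C[C@H](O[Si](C)(C)C(C)(C)C)C[C@@]1(C)O
F8 | step 21 | [(2E,4E,6E)-8-hydroxy-2,7-dimethylocta-2,4,6-trien-1-yl]triphenylphosphonium bromide | OC/C(C)=C/C=C/C=C(\C)C[P+](c1ccccc1)(c1ccccc1)c1ccccc1.[Br-]
F9 | step 21 | (1R,2R,4S)-4-[(tert-butyldimethylsilyl)oxy]-1-[(1E,3E,5E,7E,9E,11E)-13-hydroxy-3,7,12-trimethyltrideca-1,3,5,7,9,11-hexaen-1-yl]-2,6,6-trimethylcyclohexane-1,2-diol | CC(/C=C/C=C(C)/C=C/[C@@]1(O)C(C)(C)C[C@H](O[Si](C)(C)C(C)(C)C)C[C@@]1(C)O)=C\C=C\C=C(C)\CO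
F10 | step 21 | allylic bromide corresponding to F9 (13-bromo in place of 13-hydroxy) | CC(/C=C/C=C(C)/C=C/[C@@]1(O)C(C)(C)C[C@H](O[Si](C)(C)C(C)(C)C)C[C@@]1(C)O)=C\C=C\C=C(C)\CBr
A1 | alternative 1 | tert-butyldimethylsilyl ether of the 6'-hydroxy-7',8'-dihydro furanoid C15 alcohol with free 3'- and 6'-hydroxyls | CC(C)(C)[Si](C)(C)OC\C=C(/C)[C@H]1C[C@@]2(O)C(C)(C)C[C@H](O)C[C@@]2(C)O1
A2 | alternative 2 | (2R,4S)-4-[(tert-butyldimethylsilyl)oxy]-2-hydroxy-2,6,6-trimethylcyclohexan-1-one | O=C1C(C)(C)C[C@H](O[Si](C)(C)C(C)(C)C)C[C@@]1(C)O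
A3 | alternative 3 | tert-butyldimethylsilyl ether of alcohol 21 (C15 furanoid bis-silyl ether) | CC(C)(C)[Si](C)(C)OC\C=C(/C)[C@H]1C=C2C(C)(C)C[C@H](O[Si](C)(C)C(C)(C)C)C[C@@]2(C)O1
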